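## Retrosynthetic overview

1. The target, 3-[(2S)-2-hydroxypentadecyl]-5-methoxyphenol (chain numbering: C1 benzylic CH2, C2 carbinol, C3–C15 alkyl), comes from (S)-1-(3,5-dimethoxyphenyl)pentadecan-2-ol by cleavage of one of its two equivalent aryl methyl ethers, so no protecting group is needed.
2. C2–OH comes from C2–B(pin) by stereoretentive oxidation; C3–C4 and C1–C2 come from one enantioselective nickel-catalysed conjunctive coupling of 1-iodododecane with the B-vinyl ate complex of the 3,5-dimethoxybenzyl pinacol boronate.
3. Enabling feature: the carbinol carbon C2 lies between two methylene groups (benzylic C1 and chain C3). This CH2–CH(O)–CH2 triad maps onto a vinylboronate: C2 is the boron-bearing carbon (O from B), C3 is the vinyl terminus that receives C4 of the dodecyl group, and C1 is the benzyl ligand that migrates from boron to C2.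
4. The benzyl boronate comes from 3,5-dimethoxybenzyl bromide and bis(pinacolato)diboron.
5. Rings: no ring of the target is formed, since the benzene ring is purchased; the dioxaborolane is the only temporary ring and is removed in the oxidation.

Key step: step 2

Remark on the chemistry: the sense of induction of the chiral nickel catalyst is to be assigned on a first run (Mosher ester analysis of 6), and the ligand antipode that leads to the (S)-boronate is the one meant throughout. Vinyllithium is prepared halide-free from tetravinylstannane and n-BuLi immediately before use.

## Route

Step 1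
Reactants: 1 3,5-dimethoxybenzyl bromide
Product: 2 2-(3,5-dimethoxybenzyl)-4,4,5,5-tetramethyl-1,3,2-dioxaborolane
Conditions: B2pin2 (1.1 equiv), Pd(dba)2 (3 mol%), P(4-MeOC6H4)3 (6 mol%), KOAc (1.5 equiv), toluene, 50 °C
Reagents that add atoms: bis(pinacolato)diboron, CC1(C)OB(OC1(C)C)B1OC(C)(C)C(C)(C)O1
Why: Miyaura borylation of a benzylic halide (oxidative addition of the C–Br bond, acetate-assisted transmetalation with the diboron, C–B reductive elimination) should give the benzylic pinacol boronate; the aryl methyl ethers are inert and no stereocentre is involved.

Step 2
Reactants: 2 2-(3,5-dimethoxybenzyl)-4,4,5,5-tetramethyl-1,3,2-dioxaborolane; 3 1-iodododecane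
Product: 6 (S)-1-(3,5-dimethoxyphenyl)pentadecan-2-ol, via lithium B-vinyl ate complex 4 (not isolated), via secondary pinacol boronate 5 (not isolated)
Conditions: (i) vinyllithium (from tetravinylstannane, n-BuLi), THF, −78 °C → rt; (ii) 3, NiBr2·glyme (10 mol%), chiral C2-symmetric 1,2-diamine ligand L* (13 mol%; Pybox ligands as the second class to screen), THF, rt; (iii) 3 M NaOH, 30% H2O2, 0 °C → rt
Reagents that add atoms: tetravinylstannane, C=C[Sn](C=C)(C=C)C=C (source of vinyllithium, [Li]C=C); hydrogen peroxide, OO
Why: Vinyllithium adds to the boron of 2 to give the tetracoordinate ate complex 4; Ni(I)–L* takes the iodine atom from 3 and the resulting dodecyl–nickel species engages the electron-rich B-vinyl group, so that the dodecyl carbon bonds to the unsubstituted vinyl terminus (C3–C4) while the benzyl group shifts from boron to the adjacent carbon (C1–C2), either by nickel-induced 1,2-metallate shift followed by C(sp3)–C(sp3) reductive elimination or by the radical–polar crossover variant through the α-boryl radical. The closest known reaction type is the nickel-catalysed enantioselective conjunctive cross-coupling of vinylboron ate complexes with unactivated alkyl iodides. No ring is closed. The only new stereocentre, C2, is created in the 1,2-shift under control of the chiral ligand on nickel (antipode chosen for S) and is carried into 6 by the stereoretentive alkaline peroxide oxidation of the C–B bond. The step needs regioselectivity (boron on the internal vinyl carbon sends the incoming carbon to the terminal CH2 and makes the internal carbon the migration terminus), chemoselectivity (the pinacolato oxygens do not migrate and benzyl is the only other carbon ligand, so one conjunctive product is possible, with direct transfer of benzyl or vinyl to nickel as the competing path) and enantioselectivity (ligand control).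

Step 3
Reactants: 6 (S)-1-(3,5-dimethoxyphenyl)pentadecan-2-ol
Product: 7 3-[(2S)-2-hydroxypentadecyl]-5-methoxyphenol
Conditions: NaSEt (4 equiv), DMF, 140 °C; then 1 M HCl work-up
Reagents that add atoms: none
Why: Thiolate-mediated aryl methyl ether cleavage (SN2 attack of ethanethiolate on an O-methyl carbon) should stop after one cleavage because the phenoxide formed deactivates the second methoxy group; the two methoxy groups of 6 are equivalent, so only one mono-phenol can form, and the carbinol stereocentre is not touched.

## Compound list

1 | 3,5-dimethoxybenzyl bromide | COc1cc(CBr)cc(OC)c1 | starting material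
2 | 2-(3,5-dimethoxybenzyl)-4,4,5,5-tetramethyl-1,3,2-dioxaborolane | COc1cc(CB2OC(C)(C)C(C)(C)O2)cc(OC)c1 | intermediate
3 | 1-iodododecane | CCCCCCCCCCCCI | starting material
4 | lithium (3,5-dimethoxybenzyl)(pinacolato)(vinyl)borate, not isolated | [Li+].C=C[B-]1(Cc2cc(OC)cc(OC)c2)OC(C)(C)C(C)(C)O1 | intermediate
5 | 2-[(2S)-1-(3,5-dimethoxyphenyl)pentadecan-2-yl]-4,4,5,5-tetramethyl-1,3,2-dioxaborolane, not isolated | CCCCCCCCCCCCC[C@H](B1OC(C)(C)C(C)(C)O1)Cc1cc(OC)cc(OC)c1 | intermediate
6 | (S)-1-(3,5-dimethoxyphenyl)pentadecan-2-ol | CCCCCCCCCCCCC[C@H](O)Cc1cc(OC)cc(OC)c1 | intermediate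
7 | 3-[(2S)-2-hydroxypentadecyl]-5-methoxyphenol | CCCCCCCCCCCCC[C@H](O)Cc1cc(O)cc(OC)c1 | target

## Summary and risks

Total step count: 3. Longest linear sequence: 3 steps (1 → 2 → 6 → 7).

Steps most likely to fail:

1. Step 2 (key step). Enantioselectivity may be eroded by a non-selective background radical chain, and the ate complex may be diverted into direct benzyl–alkyl or vinyl–alkyl cross-coupling instead of the conjunctive pathway; the benzyl migrating group is the least precedented element. The fallback sets out from 3 and comes back at 6, using only chiral-pool epoxide chemistry. 1-Iodododecane 3 is converted with magnesium in Et2O into dodecylmagnesium iodide F1. F1 opens commercial (S)-epichlorohydrin at the epoxide CH2 under CuI catalysis (THF, −30 °C), which makes the same C3–C4 bond and gives (S)-1-chloropentadecan-2-ol F2. Aqueous NaOH closes F2 to (S)-2-tridecyloxirane F3. Commercial 3,5-dimethoxyphenylmagnesium chloride with catalytic CuI then opens F3 at its CH2 to give 6. No bond to the stereocentre is broken, so the S configuration is carried from the epichlorohydrin.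

2. Step 3. The reaction may fail to stop at the mono-phenol (over-cleavage to the resorcinol) or stall at incomplete conversion. The fallback sets out from 6 and comes back at 7. Both ethers are cleaved with BBr3 (CH2Cl2, −78 → 0 °C; the secondary alcohol is held as its borate and released on work-up) to give (S)-5-(2-hydroxypentadecyl)benzene-1,3-diol F4. F4 is then mono-methylated with MeI (1 equiv) and K2CO3 in acetone to give 7; only the phenols are deprotonated, and recovered F4 and any re-formed 6 are recycled.

3. Step 1. The electron-rich benzyl bromide may undergo reductive homocoupling to the bibenzyl, and the benzylic boronate may protodeboronate during purification. The fallback sets out from 1 and comes back at 2. Bromide 1 is added slowly to magnesium in Et2O at 0 °C to form (3,5-dimethoxybenzyl)magnesium bromide F5, which is quenched at −78 °C with 2-isopropoxy-4,4,5,5-tetramethyl-1,3,2-dioxaborolane to give 2 without a transition metal.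

## Further compounds

F1 | step 2 | dodecylmagnesium iodide | CCCCCCCCCCCC[Mg]I
F2 | step 2 | (S)-1-chloropentadecan-2-ol | CCCCCCCCCCCCC[C@H](O)CCl
F3 | step 2 | (S)-2-tridecyloxirane | CCCCCCCCCCCCC[C@H]1CO1
F4 | step 3 | (S)-5-(2-hydroxypentadecyl)benzene-1,3-diol | CCCCCCCCCCCCC[C@H](O)Cc1cc(O)cc(O)c1
F5 | step 1 | (3,5-dimethoxybenzyl)magnesium bromide | COc1cc(C[Mg]Br)cc(OC)c1
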